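The four-membered ring is C4–C5–C11–C10 (longipinane numbering, C1 = ketone), and everything rests on its C4–C10 bond. The key step closes this ring last. A Lewis acid opens a 9,10-epoxide on a cis-fused bicyclo[5.4.0]undecane, and C4, the γ-carbon of the C1 silyl dienol ether, attacks C10 (4-exo vinylogous Mukaiyama opening). One operation should give the cyclobutane, the quaternary C10, the C9 carbinol and the C1 enone that later takes the C3 methyl. It exploits that C4 is γ to the C1 carbonyl and 1,4 to C10, and that C9 carries oxygen. The precursor arises from a Diels–Alder adduct of 4,4-dimethylcyclopentenone, recut by ozonolysis, alkoxyallylboration and ring-closing metathesis.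

Key step: step 16

Remark on numbering: C1 = ring C=O, C2 = CH2, C3 = CH(CH3), C4 = CH next to C3, C5 = CH between C4 and C11 that bears C6 (CMe2), C7/C8/C9 = oxygenated carbons (C7 next to C6), C10 = C(CH3), C11 = CH between C10 and C1. Bicyclic compounds without the C4–C10 bond are named 4,10-secolongipinanes with the same numbers, and "15-nor" means no methyl on C3.

Assumption: the (R)-oxazaborolidinium ion of step 2 is taken to expose the enone face that leads to (3aS,7aS)-4; if the sense proves opposite, its enantiomer is used.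

Step 1
Reactants: 1 (E)-but-2-enal
Product: 2 (E)-1-(tert-butyldimethylsilyloxy)buta-1,3-diene
Conditions: TBSOTf, Et3N, Et2O, 0 °C → rt
Reagents that add atoms: tert-butyldimethylsilyl triflate, CC(C)(C)[Si](C)(C)OS(=O)(=O)C(F)(F)F
Why: Soft enolisation (1,4-O-silylation) of the enal, in which Et3N removes a γ-proton of the O-silylated aldehyde, should give the E-dienyl silyl ether.

Step 2
Reactants: 2 (E)-1-(tert-butyldimethylsilyloxy)buta-1,3-diene; 3 4,4-dimethylcyclopent-2-en-1-one
Product: 4 (3aS,7R,7aS)-7-(tert-butyldimethylsilyloxy)-3,3-dimethyl-2,3,3a,4,7,7a-hexahydro-1H-inden-1-one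
Conditions: (R)-3,3-diphenyl-1-(o-tolyl)tetrahydro-1H,3H-pyrrolo[1,2-c][1,3,2]oxazaborole·HNTf2 (20 mol%), CH2Cl2, −78 → −40 °C
Reagents that add atoms: none
Why: Diels–Alder reaction in which the unsubstituted diene terminus bonds to the enone β-carbon (future C5), suprafacial addition gives the cis ring fusion (C5, C11), the endo mode puts the silyloxy group cis to the acyl bond, and the chiral boron Lewis acid blocks one enone face to set the absolute configuration.

Step 3
Reactants: 4 Diels–Alder adduct
Product: 6 7-(tert-butyldimethylsilyloxy)-3,3-dimethyl-3a,4,7,7a-tetrahydro-3H-inden-1-yl triflate (stereocentres as in 4), via potassium enolate 5 (not isolated)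
Conditions: KN(SiMe3)2, THF, −78 °C; then PhNTf2
Reagents that add atoms: N-phenylbis(trifluoromethanesulfonimide), FC(F)(F)S(=O)(=O)N(c1ccccc1)S(=O)(=O)C(F)(F)F
Why: Kinetic enolate formation at the methylene (not at the hindered ring-fusion methine, whose enolate would expel the β-silyloxy group) followed by O-triflation should give the enol triflate regioselectively.

Step 4
Reactants: 6 enol triflate
Product: 7 7-(tert-butyldimethylsilyloxy)-1,3,3-trimethyl-3a,4,7,7a-tetrahydro-3H-indene (stereocentres as in 4)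
Conditions: MeMgBr, Fe(acac)3 (5 mol%), THF–NMP, −30 °C
Reagents that add atoms: methylmagnesium bromide, C[Mg]Br
Why: Kumada-type cross-coupling of the alkenyl triflate under Fe(acac)3 catalysis installs the methyl group that becomes the C10 methyl without touching the silyl ether.

Step 5
Reactants: 7 trimethyl diene
Product: 8 2-[all-cis-6-acetyl-5-(tert-butyldimethylsilyloxy)cyclohex-3-en-1-yl]-2-methylpropanal
Conditions: O3 (1.0 equiv, dye end-point), pyridine, CH2Cl2, −78 °C
Reagents that add atoms: ozone, [O-][O+]=O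
Why: Ozonolysis should cleave the electron-rich trisubstituted cyclopentene ahead of the disubstituted alkene deactivated by the allylic silyloxy group, and pyridine turns the carbonyl oxide directly into the carbonyls under non-basic conditions that keep C11 and the β-silyloxy ketone intact.

Step 6
Reactants: 8 keto aldehyde; 9 3-(methoxymethoxy)prop-1-ene
Product: 12 (3S,4S)-5-[all-cis-6-acetyl-5-(tert-butyldimethylsilyloxy)cyclohex-3-en-1-yl]-3-(methoxymethoxy)-5-methylhex-1-en-4-ol, via γ-alkoxyallylborane 10 (not isolated), via borinate 11 (not isolated)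
Conditions: 9, sec-BuLi, THF, −78 °C; (+)-Ipc2BOMe; BF3·OEt2; then 8, −78 °C; H2O2, pH 7 buffer, 0 °C
Reagents that add atoms: none
Why: Asymmetric γ-alkoxyallylboration through a chair Zimmerman–Traxler transition state, in which the Z-borane gives the syn relationship and the isopinocampheyl groups choose the aldehyde face, should set C7 and C8 while the ketone does not react at −78 °C.

Step 7
Reactants: 12 syn-alkoxyallylation product
Product: 13 (3S,4S)-3-(methoxymethoxy)-5-methyl-5-[all-cis-6-(prop-1-en-2-yl)-5-(tert-butyldimethylsilyloxy)cyclohex-3-en-1-yl]hex-1-en-4-ol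
Conditions: Cp2TiMe2 (3 equiv), toluene–THF, 65 °C, dark
Reagents that add atoms: Cp2TiMe2 (dimethyltitanocene), C[Ti](C)(C1C=CC=C1)C1C=CC=C1
Why: Petasis methylenation converts the hindered, enolisable methyl ketone into the isopropenyl group under non-basic conditions, so C11 should not epimerise.

Step 8
Reactants: 13 triene
Product: 14 1-(tert-butyldimethylsilyloxy)-8-(methoxymethoxy)-15-nor-4,10-secolongipina-2,9-dien-7-ol
Conditions: (H2IMes)(PCy3)Cl2Ru=CHPh (second-generation Grubbs catalyst, 10 mol%), toluene, 80 °C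
Reagents that add atoms: none
Why: Ring-closing metathesis of the isopropenyl and vinyl groups, held cis on the cyclohexene, should close the seven-membered ring as the trisubstituted C9=C10 alkene with loss of ethene.

Step 9
Reactants: 15 angelic acid
Product: 16 angelic 2,4,6-trichlorobenzoic anhydride
Conditions: 2,4,6-trichlorobenzoyl chloride (1.0 equiv), Et3N (1.05 equiv), toluene, rt; filtration from Et3NHCl under argon; kept as a toluene solution at −20 °C
Reagents that add atoms: 2,4,6-trichlorobenzoyl chloride, O=C(Cl)c1c(Cl)cc(Cl)cc1Cl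
Why: Yamaguchi mixed-anhydride formation, in which the triethylammonium carboxylate of 15 is acylated by the aroyl chloride, should keep the Z double bond because no nucleophilic catalyst is present, and the salt-free solution serves both later esterifications.

Step 10
Reactants: 14 bicyclic diene alcohol; 16 angelic 2,4,6-trichlorobenzoic anhydride
Product: 17 7-angeloyloxy-1-(tert-butyldimethylsilyloxy)-8-(methoxymethoxy)-15-nor-4,10-secolongipina-2,9-diene
Conditions: 16 (3 equiv), Et3N (1.2 equiv), toluene, 80 °C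
Reagents that add atoms: none
Why: Yamaguchi-type esterification, in which the alcohol attacks the angeloyl carbonyl because the aroyl carbonyl is shielded by its two ortho chlorines, is run without DMAP to avoid Z to E isomerisation and acylates the only free hydroxyl (C7) while C8 stays masked as its MOM ether.

Step 11
Reactants: 17 C7 angelate
Product: 19 7-angeloyloxy-1-(tert-butyldimethylsilyloxy)-15-nor-4,10-secolongipina-2,9-dien-8-ol, via bromomethyl ether 18 (not isolated)
Conditions: Me2BBr, CH2Cl2, −78 °C; then NaHCO3, THF–H2O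
Reagents that add atoms: none
Why: Lewis-acid acetal cleavage at −78 °C removes the MOM group through its bromomethyl ether and should leave the silyl ether, the ester and the alkenes untouched.

Step 12
Reactants: 19 C8 allylic alcohol
Product: 20 7-angeloyloxy-1-(tert-butyldimethylsilyloxy)-9,10-epoxy-15-nor-4,10-secolongipin-2-en-8-ol (epoxide oxygen cis to 8-OH)
Conditions: VO(acac)2 (5 mol%), t-BuOOH, CH2Cl2, 0 °C
Reagents that add atoms: tert-butyl hydroperoxide, CC(C)(C)OO
Why: Hydroxyl-directed epoxidation delivers oxygen to the C9=C10 alkene syn to the allylic C8 hydroxyl, which is also the convex face, and so fixes C9 and the epoxide face that the ring closure needs.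

Step 13
Reactants: 20 epoxy silyl ether
Product: 21 7-angeloyloxy-9,10-epoxy-15-nor-4,10-secolongipin-2-ene-1,8-diol
Conditions: Bu4NF, AcOH, THF, 0 °C → rt
Reagents that add atoms: none
Why: Buffered fluoride desilylation frees the allylic C1 alcohol without opening the epoxide or inducing acyl migration.

Step 14
Reactants: 21 diol
Product: 22 7-angeloyloxy-9,10-epoxy-8-hydroxy-15-nor-4,10-secolongipin-2-en-1-one
Conditions: MnO2, CH2Cl2, rt
Reagents that add atoms: none
Why: MnO2 oxidises only the allylic C1 alcohol, giving the enone under neutral conditions that spare the β,γ-epoxide.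

Step 15
Reactants: 22 epoxy enone
Product: 23 7-angeloyloxy-1,8-bis(tert-butyldimethylsilyloxy)-9,10-epoxy-15-nor-4,10-secolongipina-1,3-diene
Conditions: TBSOTf (2.5 equiv), Et3N, CH2Cl2, −78 → −40 °C
Reagents that add atoms: tert-butyldimethylsilyl triflate, CC(C)(C)[Si](C)(C)OS(=O)(=O)C(F)(F)F
Why: Soft enolisation silylates the C8 hydroxyl and the enone oxygen, and Et3N should remove the axial γ-proton at C4 to give the linear dienol ether, because the α′-proton at C11 is equatorial (C10 axial on the cis-fused ring) and hindered.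

Step 16
Reactants: 23 epoxy silyl dienol ether
Product: 24 7-angeloyloxy-8-(tert-butyldimethylsilyloxy)-9-hydroxy-15-norlongipin-2-en-1-one
Conditions: MeAlCl2 (2.2 equiv), CH2Cl2, −78 °C; then NaHCO3 (aq)
Reagents that add atoms: none
Why: Proposed new method: MeAlCl2 binds the epoxide oxygen, the C10–O bond ionises at the tertiary carbon, and C4, the γ-carbon of the silyl dienol ether, attacks C10 from the rear in a vinylogous Mukaiyama reaction, after which the silyloxocarbenium ion loses TBSCl to leave the C1 enone. The closest known reaction types are MeAlCl2-promoted epoxide-initiated cation–olefin cyclisations that end on a silyl enol ether (six-membered rings) and the biogenetic terpinyl to pinyl closure, but a four-membered ring has not been made this way. The cyclobutane (C4–C5–C11–C10) closes 4-exo-tet at the epoxide and enolexo at the nucleophile, whereas attack by C2 would be enolendo and is geometrically excluded. C10 is set by inversion (anti opening) and C9 keeps the configuration from step 12, so the 9-hydroxyl and C4 end up anti as in the target, while C4 and C11 follow from the cis ring fusion. The step needs opening at C10 and not C9, and C–C bond formation ahead of hydride shift or ether formation, which the substrate secures through the tertiary centre, the inductive deactivation of C9 by the C8 silyloxy group, the non-nucleophilic C7 ester and the axial C10 substituent that sits 1,3 over C4. Release of epoxide strain pays for the cyclobutane, and loss of the silyl group makes the closure irreversible.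

Step 17
Reactants: 24 tricyclic enone
Product: 25 7-angeloyloxy-8-(tert-butyldimethylsilyloxy)-9-hydroxylongipinan-1-one
Conditions: Me2CuLi (3 equiv, from MeLi and CuI), Et2O, −78 °C; then NH4Cl (aq)
Reagents that add atoms: lithium dimethylcuprate Me2CuLi, [Li+].C[Cu-]C
Why: Conjugate addition of the Gilman cuprate to the strained enone should occur on the face away from the C10 bridge and its methyl, which sets C3, and the far less electrophilic angelate does not react at −78 °C.

Step 18
Reactants: 25 hydroxy ketone; 16 angelic 2,4,6-trichlorobenzoic anhydride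
Product: 26 7,9-bis(angeloyloxy)-8-(tert-butyldimethylsilyloxy)longipinan-1-one
Conditions: 16 (5 equiv), Et3N (1.2 equiv), toluene, 90 °C
Reagents that add atoms: none
Why: Yamaguchi-type esterification of the hindered neopentyl C9 alcohol with the preformed mixed anhydride at raised temperature, again without DMAP, should keep the Z geometry.

Step 19
Reactants: 26 silyl-protected diester
Product: 27 (3R,4S,5S,7S,8R,9S,10R,11R)-7,9-bis[(Z)-2-methylbut-2-enoyloxy]-8-hydroxylongipinan-1-one
Conditions: HF·pyridine, THF, 0 °C → rt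
Reagents that add atoms: none
Why: Acidic fluoride desilylation frees the C8 hydroxyl under conditions that should not cause acyl migration between the neighbouring esters.

Compound list
1 | (E)-but-2-enal | C/C=C/C=O | starting material
2 | (E)-1-(tert-butyldimethylsilyloxy)buta-1,3-diene | C=C/C=C/O[Si](C)(C)C(C)(C)C | intermediate
3 | 4,4-dimethylcyclopent-2-en-1-one | O=C1C=CC(C)(C)C1 | starting material
4 | (3aS,7R,7aS)-7-(tert-butyldimethylsilyloxy)-3,3-dimethyl-2,3,3a,4,7,7a-hexahydro-1H-inden-1-one (cis-fused, OTBS cis to the C7a–C1 bond) | O=C1CC(C)(C)[C@H]2CC=C[C@@H](O[Si](C)(C)C(C)(C)C)[C@@H]12 | intermediate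
5 | potassium enolate of 4 (C1–O−, C1=C2) | [K+].[O-]C1=CC(C)(C)[C@H]2CC=C[C@@H](O[Si](C)(C)C(C)(C)C)[C@@H]12 | intermediate
6 | 7-(tert-butyldimethylsilyloxy)-3,3-dimethyl-3a,4,7,7a-tetrahydro-3H-inden-1-yl triflate (stereocentres as in 4) | FC(F)(F)S(=O)(=O)OC1=CC(C)(C)[C@H]2CC=C[C@@H](O[Si](C)(C)C(C)(C)C)[C@@H]12 | intermediate
7 | 7-(tert-butyldimethylsilyloxy)-1,3,3-trimethyl-3a,4,7,7a-tetrahydro-3H-indene (stereocentres as in 4) | CC1=CC(C)(C)[C@H]2CC=C[C@@H](O[Si](C)(C)C(C)(C)C)[C@@H]12 | intermediate
8 | 2-[all-cis-6-acetyl-5-(tert-butyldimethylsilyloxy)cyclohex-3-en-1-yl]-2-methylpropanal | CC(=O)[C@@H]1[C@H](O[Si](C)(C)C(C)(C)C)C=CC[C@@H]1C(C)(C)C=O | intermediate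
9 | 3-(methoxymethoxy)prop-1-ene (allyl methoxymethyl ether) | C=CCOCOC | starting material
10 | [(Z)-3-(methoxymethoxy)prop-2-en-1-yl]bis(isopinocampheyl)borane from (+)-Ipc2BOMe | COCO/C=C\CB([C@@H]1[C@@H](C)[C@@H]2C[C@H](C1)C2(C)C)[C@@H]1[C@@H](C)[C@@H]2C[C@H](C1)C2(C)C | intermediate
11 | bis(isopinocampheyl)borinate of 12 (B–O on C7) | CC(=O)[C@@H]1[C@H](O[Si](C)(C)C(C)(C)C)C=CC[C@@H]1C(C)(C)[C@H](OB([C@@H]2[C@@H](C)[C@@H]3C[C@H](C2)C3(C)C)[C@@H]2[C@@H](C)[C@@H]3C[C@H](C2)C3(C)C)[C@@H](OCOC)C=C | intermediate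
12 | (3S,4S)-5-[all-cis-6-acetyl-5-(tert-butyldimethylsilyloxy)cyclohex-3-en-1-yl]-3-(methoxymethoxy)-5-methylhex-1-en-4-ol (syn) | CC(=O)[C@@H]1[C@H](O[Si](C)(C)C(C)(C)C)C=CC[C@@H]1C(C)(C)[C@H](O)[C@@H](OCOC)C=C | intermediate
13 | (3S,4S)-3-(methoxymethoxy)-5-methyl-5-[all-cis-6-(prop-1-en-2-yl)-5-(tert-butyldimethylsilyloxy)cyclohex-3-en-1-yl]hex-1-en-4-ol | C=C(C)[C@@H]1[C@H](O[Si](C)(C)C(C)(C)C)C=CC[C@@H]1C(C)(C)[C@H](O)[C@@H](OCOC)C=C | intermediate
14 | 1-(tert-butyldimethylsilyloxy)-8-(methoxymethoxy)-15-nor-4,10-secolongipina-2,9-dien-7-ol (H-5/H-11 cis, 7-O/8-O trans) | O[C@@H]1[C@@H](OCOC)C=C(C)[C@@H]2[C@H](O[Si](C)(C)C(C)(C)C)C=CC[C@@H]2C1(C)C | intermediate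
15 | angelic acid, (Z)-2-methylbut-2-enoic acid | C/C=C(/C)C(=O)O | starting material
16 | angelic 2,4,6-trichlorobenzoic anhydride | C/C=C(/C)C(=O)OC(=O)c1c(Cl)cc(Cl)cc1Cl | intermediate
17 | 7-angeloyloxy-1-(tert-butyldimethylsilyloxy)-8-(methoxymethoxy)-15-nor-4,10-secolongipina-2,9-diene | C/C=C(/C)C(=O)O[C@@H]1[C@@H](OCOC)C=C(C)[C@@H]2[C@H](O[Si](C)(C)C(C)(C)C)C=CC[C@@H]2C1(C)C | intermediate
18 | 8-O-bromomethyl ether of 19 | C/C=C(/C)C(=O)O[C@@H]1[C@@H](OCBr)C=C(C)[C@@H]2[C@H](O[Si](C)(C)C(C)(C)C)C=CC[C@@H]2C1(C)C | intermediate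
19 | 7-angeloyloxy-1-(tert-butyldimethylsilyloxy)-15-nor-4,10-secolongipina-2,9-dien-8-ol | C/C=C(/C)C(=O)O[C@@H]1[C@@H](O)C=C(C)[C@@H]2[C@H](O[Si](C)(C)C(C)(C)C)C=CC[C@@H]2C1(C)C | intermediate
20 | 7-angeloyloxy-1-(tert-butyldimethylsilyloxy)-9,10-epoxy-15-nor-4,10-secolongipin-2-en-8-ol (epoxide cis to 8-OH) | C/C=C(/C)C(=O)O[C@@H]1[C@@H](O)[C@H]2O[C@@]2(C)[C@@H]3[C@H](O[Si](C)(C)C(C)(C)C)C=CC[C@@H]3C1(C)C | intermediate
21 | 7-angeloyloxy-9,10-epoxy-15-nor-4,10-secolongipin-2-ene-1,8-diol | C/C=C(/C)C(=O)O[C@@H]1[C@@H](O)[C@H]2O[C@@]2(C)[C@@H]3[C@H](O)C=CC[C@@H]3C1(C)C | intermediate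
22 | 7-angeloyloxy-9,10-epoxy-8-hydroxy-15-nor-4,10-secolongipin-2-en-1-one | C/C=C(/C)C(=O)O[C@@H]1[C@@H](O)[C@H]2O[C@@]2(C)[C@@H]3C(=O)C=CC[C@@H]3C1(C)C | intermediate
23 | 7-angeloyloxy-1,8-bis(tert-butyldimethylsilyloxy)-9,10-epoxy-15-nor-4,10-secolongipina-1,3-diene | C/C=C(/C)C(=O)O[C@@H]1[C@@H](O[Si](C)(C)C(C)(C)C)[C@H]2O[C@@]2(C)[C@@H]3C(O[Si](C)(C)C(C)(C)C)=CC=C[C@@H]3C1(C)C | intermediate
24 | 7-angeloyloxy-8-(tert-butyldimethylsilyloxy)-9-hydroxy-15-norlongipin-2-en-1-one | C/C=C(/C)C(=O)O[C@@H]1[C@@H](O[Si](C)(C)C(C)(C)C)[C@@H](O)[C@]2(C)[C@@H]3[C@@H]([C@H]2C(=O)C=C3)C1(C)C | intermediate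
25 | 7-angeloyloxy-8-(tert-butyldimethylsilyloxy)-9-hydroxylongipinan-1-one (3-methyl anti to the C10 bridge) | C/C=C(/C)C(=O)O[C@@H]1[C@@H](O[Si](C)(C)C(C)(C)C)[C@@H](O)[C@]2(C)[C@@H]3[C@@H]([C@H]2C(=O)C[C@H]3C)C1(C)C | intermediate
26 | 7,9-bis(angeloyloxy)-8-(tert-butyldimethylsilyloxy)longipinan-1-one | C/C=C(/C)C(=O)O[C@@H]1[C@@H](O[Si](C)(C)C(C)(C)C)[C@@H](OC(=O)/C(C)=C\C)[C@]2(C)[C@@H]3[C@@H]([C@H]2C(=O)C[C@H]3C)C1(C)C | intermediate
27 | (3R,4S,5S,7S,8R,9S,10R,11R)-7,9-bis[(Z)-2-methylbut-2-enoyloxy]-8-hydroxylongipinan-1-one | C/C=C(/C)C(=O)O[C@@H]1[C@@H](O)[C@@H](OC(=O)/C(C)=C\C)[C@]2(C)[C@@H]3[C@@H]([C@H]2C(=O)C[C@H]3C)C1(C)C | target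

Total step count: 19. Longest linear sequence: 18 steps (1 → 27; step 9 is a side branch that makes 16).

Steps most likely to fail

Step 16 (Proposed new method). A hydride shift or elimination at the activated epoxide may outrun C–C bond formation. Fallback with known chemistry: the C4–C10 bond is made by a 4-exo-tet enolate C-alkylation with the polarity of the two carbons exchanged. Setting out from 23, NBS (THF, −78 °C) should brominate the dienol ether at C4 on the face opposite the axial C11 substituent to give 7-angeloyloxy-4-bromo-8-(tert-butyldimethylsilyloxy)-9,10-epoxy-15-nor-4,10-secolongipin-2-en-1-one F1. BF3·OEt2 (CH2Cl2, −78 °C) then induces the Meinwald rearrangement (1,2-hydride shift from C9 to C10) to 7-angeloyloxy-4-bromo-8-(tert-butyldimethylsilyloxy)-15-nor-4,10-secolongipin-2-ene-1,9-dione F2. KOtBu (THF, −78 → 0 °C) forms the C9/C10 enolate, which displaces the allylic bromide with inversion (anti elimination is blocked because H-5 is cis to bromine) to give 7-angeloyloxy-8-(tert-butyldimethylsilyloxy)-15-norlongipin-2-ene-1,9-dione F3. NaBH4 (CH2Cl2–MeOH, −78 °C) should reduce the saturated α-silyloxy C9 ketone, not the enone, from the face opposite the C8 silyloxy group, and the route is rejoined at 24.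

Step 15. Enolisation toward C11 followed by β-elimination would open the epoxide. Fallback: the dienol ether is made without any deprotonation next to the carbonyl, by conjugate sulfoniosilylation and elimination. Setting out from 22, Me2S and TBSOTf (2,6-lutidine, CH2Cl2, −78 °C) add 1,4 to the enone and silylate the C8 hydroxyl to give 7-angeloyloxy-1,8-bis(tert-butyldimethylsilyloxy)-3-(dimethylsulfonio)-9,10-epoxy-15-nor-4,10-secolongipin-1-ene triflate F4. DBU then removes a C4 proton with loss of Me2S, which can only give the 1,3-diene, and the route is rejoined at 23.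

Step 2. The hindered enone may react slowly or with poor facial control, and the acid-sensitive silyloxydiene may decompose under the strong Lewis acid. Fallback: setting out from 2 and 3, the cycloaddition is run with an achiral Lewis acid (EtAlCl2, CH2Cl2, −78 °C) to the racemate, i.e. 4 together with (3aR,7S,7aR)-7-(tert-butyldimethylsilyloxy)-3,3-dimethyl-2,3,3a,4,7,7a-hexahydro-1H-inden-1-one F5. The two are separated by preparative chromatography on a chiral stationary phase, and the route is rejoined at 4.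

Further compounds
F1 | step 16 | 7-angeloyloxy-4-bromo-8-(tert-butyldimethylsilyloxy)-9,10-epoxy-15-nor-4,10-secolongipin-2-en-1-one (Br trans to the C11–C10 bond) | C/C=C(/C)C(=O)O[C@@H]1[C@@H](O[Si](C)(C)C(C)(C)C)[C@H]2O[C@@]2(C)[C@@H]3C(=O)C=C[C@@H](Br)[C@@H]3C1(C)C
F2 | step 16 | 7-angeloyloxy-4-bromo-8-(tert-butyldimethylsilyloxy)-15-nor-4,10-secolongipin-2-ene-1,9-dione | C/C=C(/C)C(=O)O[C@@H]1[C@@H](O[Si](C)(C)C(C)(C)C)C(=O)[C@@H](C)[C@@H]2C(=O)C=C[C@@H](Br)[C@@H]2C1(C)C
F3 | step 16 | 7-angeloyloxy-8-(tert-butyldimethylsilyloxy)-15-norlongipin-2-ene-1,9-dione | C/C=C(/C)C(=O)O[C@@H]1[C@@H](O[Si](C)(C)C(C)(C)C)C(=O)[C@]2(C)[C@@H]3[C@@H]([C@H]2C(=O)C=C3)C1(C)C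
F4 | step 15 | 7-angeloyloxy-1,8-bis(tert-butyldimethylsilyloxy)-3-(dimethylsulfonio)-9,10-epoxy-15-nor-4,10-secolongipin-1-ene triflate (C3 epimers) | C/C=C(/C)C(=O)O[C@@H]1[C@@H](O[Si](C)(C)C(C)(C)C)[C@H]2O[C@@]2(C)[C@@H]3C(O[Si](C)(C)C(C)(C)C)=CC([S+](C)C)C[C@@H]3C1(C)C.[O-]S(=O)(=O)C(F)(F)F
F5 | step 2 | (3aR,7S,7aR)-7-(tert-butyldimethylsilyloxy)-3,3-dimethyl-2,3,3a,4,7,7a-hexahydro-1H-inden-1-one | O=C1CC(C)(C)[C@@H]2CC=C[C@H](O[Si](C)(C)C(C)(C)C)[C@H]12
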